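**Retrosynthetic overview**
1. The target SMILES encodes a cis-fused decalin (H-5, CH3-10 and the C9 CH2OAr arm on one face; 2-OAc equatorial on the other), so the usual late coupling of isofraxidin with a finished trans-drimane alcohol is not used.
2. Key disconnection C9–C10: a Me2AlCl-promoted intramolecular conjugate ene reaction of monocyclic enone 12, which already carries the coumarin ether, closes ring B last, forces the cis fusion, sets C10 and C9 and leaves the exocyclic methylene.
3. 12 comes from isofraxidin and an acyclic (Z)-allylic alcohol (Mitsunobu); the (Z)-alkene that decides C9 comes from syn-addition of Me2CuLi to an ynoate.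
4. Ring A with its gem-dimethyl group, the C10 methyl and the C5 stereocentre is bought as (R)-α-ionone; allylic oxidation and α′-acetoxylation add both ring A oxygens.
5. Ring order: ring A (chiral pool) and the coumarin (purchased) first, ring B last; the ring A ketol is then transposed (C2=O/C3–OH to C2–OAc/C3=O) and C2 equilibrated.

Assumption: (R)-(+)-α-ionone (1, high ee) and isofraxidin (10) are taken as purchasable.
Convention: terpenoid carbons carry drimane numbers (C11 = CH2O carbon, C12 = methylene carbon); β = the face of the C10 methyl; Ar = 6,8-dimethoxy-2-oxo-2H-chromen-7-yl; "5β-drimane" means H-5 β (cis fusion) with CH3-10 β and the C9 arm β.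

Step 1
Reactants: 1 (R)-α-ionone
Product: 2 (R)-dihydro-α-ionone [4-[(1R)-2,6,6-trimethylcyclohex-2-en-1-yl]butan-2-one]
Conditions: H2 (1 atm), RhCl(PPh3)3 (3 mol %), benzene, rt
Reagents that add atoms: none
Why: Chemoselective homogeneous hydrogenation in which RhCl(PPh3)3 saturates the disubstituted conjugated C=C much faster than the trisubstituted ring alkene and leaves the ketone and the existing stereocentre (future C5) untouched.

Step 2
Reactants: 2 (R)-dihydro-α-ionone
Product: 4 (6R)-6-(but-3-yn-1-yl)-1,5,5-trimethylcyclohex-1-ene, via enol diethyl phosphate 3 (not isolated)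
Conditions: LiN(iPr)2 (1.05 equiv), THF, −78 °C; ClP(O)(OEt)2, −78 °C to rt; then LiN(iPr)2 (2.3 equiv), −78 °C to rt; H2O
Reagents that add atoms: diethyl chlorophosphate CCOP(=O)(Cl)OCC (its atoms are in 3 only; none remain in 4)
Why: Negishi conversion of a methyl ketone into a terminal alkyne by kinetic enolisation at the methyl group, O-phosphorylation and double base-induced elimination, with no effect on the remote stereocentre.

Step 3
Reactants: 4 terminal alkyne
Product: 5 methyl 5-[(1R)-2,6,6-trimethylcyclohex-2-en-1-yl]pent-2-ynoate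
Conditions: n-BuLi (1.05 equiv), THF, −78 °C; then ClCO2Me, −78 to 0 °C
Reagents that add atoms: methyl chloroformate COC(=O)Cl
Why: Acetylide C-acylation, in which the lithium acetylide attacks the chloroformate and installs the carbon that becomes C11.

Step 4
Reactants: 5 ynoate
Product: 6 methyl (2Z)-3-methyl-5-[(1R)-2,6,6-trimethylcyclohex-2-en-1-yl]pent-2-enoate
Conditions: Me2CuLi (1.2 equiv, from MeLi and CuI), THF, −78 °C; MeOH quench at −78 °C
Reagents that add atoms: lithium dimethylcuprate [Li+].C[Cu-]C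
Why: Conjugate addition of a dialkylcuprate to an ynoate (carbocupration), where methyl and copper add syn and cold protonation with retention gives the (2Z)-enoate (ester cis to the long chain) that later places C11 on the β face of C9.

Step 5
Reactants: 6 (Z)-enoate
Product: 7 methyl (2Z)-3-methyl-5-[(1R)-2,6,6-trimethyl-4-oxocyclohex-2-en-1-yl]pent-2-enoate
Conditions: CrO3 (15 equiv), 3,5-dimethylpyrazole (15 equiv), CH2Cl2, −20 °C
Reagents that add atoms: chromium trioxide O=[Cr](=O)=O
Why: Allylic oxidation with the CrO3–3,5-dimethylpyrazole complex, which converts the only allylic CH2 of the electron-rich ring alkene into the enone carbonyl (future C2) while the electron-poor enoate and the γ-stereocentre survive.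

Step 6
Reactants: 7 enone ester
Product: 8 methyl (2Z)-5-[(1S,5R)-5-acetoxy-2,6,6-trimethyl-4-oxocyclohex-2-en-1-yl]-3-methylpent-2-enoate
Conditions: Mn(OAc)3·2H2O (3 equiv), benzene, reflux (Dean–Stark)
Reagents that add atoms: manganese triacetate CC(=O)O[Mn](OC(C)=O)OC(C)=O
Why: α′-Acetoxylation of an enone through its manganese enolate, where C3 is the only α′ position and acetate is delivered to the face away from the pseudoaxial side chain to give the trans (3β, pseudoequatorial) acetate, the minor epimer being removed by chromatography.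

Step 7
Reactants: 8 acetoxy enone ester
Product: 9 (4S,6R)-4-[(3Z)-5-hydroxy-3-methylpent-3-en-1-yl]-3,5,5-trimethylcyclohex-2-ene-1,6-diol (both C1 epimers)
Conditions: iBu2AlH (7 equiv), CH2Cl2, −78 to 0 °C; aq KNaC4H4O6 (potassium sodium tartrate)
Reagents that add atoms: none
Why: Global hydride reduction in which the ester gives the primary allylic alcohol, the acetate is cleaved and the enone is reduced 1,2 to a carbinol mixture that step 9 erases.

Step 8
Reactants: 9 triol; 10 isofraxidin (7-hydroxy-6,8-dimethoxy-2H-chromen-2-one)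
Product: 11 7-{[(2Z)-5-[(1S,5R)-4,5-dihydroxy-2,6,6-trimethylcyclohex-2-en-1-yl]-3-methylpent-2-en-1-yl]oxy}-6,8-dimethoxy-2H-chromen-2-one (both C4 carbinol epimers)
Conditions: PPh3 (1.2 equiv), DIAD (1.2 equiv), THF, 0 °C to rt
Reagents that add atoms: none
Why: Mitsunobu etherification, in which the acidic phenol (pKa about 8) displaces the activated primary allylic hydroxyl by SN2 much faster than either secondary hydroxyl and the (Z) geometry is kept.

Step 9
Reactants: 11 aryl ether diol
Product: 12 7-{[(2Z)-5-[(1S,5R)-5-hydroxy-2,6,6-trimethyl-4-oxocyclohex-2-en-1-yl]-3-methylpent-2-en-1-yl]oxy}-6,8-dimethoxy-2H-chromen-2-one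
Conditions: MnO2 (activated, 15 equiv), CH2Cl2, rt
Reagents that add atoms: none
Why: Selective allylic alcohol oxidation with MnO2, which restores the enone and leaves the non-allylic C3 hydroxyl.

Step 10
Reactants: 12 α′-hydroxy enone aryl ether
Product: 13 3β-hydroxy-11-[(6,8-dimethoxy-2-oxo-2H-chromen-7-yl)oxy]-5β-drim-8(12)-en-2-one
Conditions: Me2AlCl (3.5 equiv), CH2Cl2 (0.01 M), −78 to −20 °C; aq KNaC4H4O6
Reagents that add atoms: none
Why: Proposed new method: Me2AlCl turns the C3 hydroxyl into an aluminium alkoxide that chelates and activates the enone, the tethered trisubstituted alkene adds through C9 to C10 (tertiary cation character at C8) on the only face the three-carbon tether can reach, which makes the fusion cis (H-5 and CH3-10 both β), a chair-like ring B puts the CH2OAr group that is cis to the chain in the (Z)-alkene axial (C11 β), and a hydrogen of the C8 methyl passes to C1 through a six-membered ene transition state to leave the exocyclic methylene; the closest known reaction type is the alkylaluminium halide-promoted conjugate ene (cation–olefin) addition of alkenes to enones, here as an intramolecular type 2 ene reaction.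

Step 11
Reactants: 13 bicyclic ketol
Product: 14 11-[(6,8-dimethoxy-2-oxo-2H-chromen-7-yl)oxy]-5β-drim-8(12)-ene-2β,3β-diol
Conditions: NaBH4 (1.5 equiv), CeCl3·7H2O (1.5 equiv), MeOH, −40 °C
Reagents that add atoms: none
Why: Luche-type 1,2-reduction, in which hydride reaches C2 from the α face because the axial β trajectory is blocked by the syn-axial methyls on C4 and C10, giving the axial 2β-alcohol cis to the 3β-hydroxyl without touching the coumarin or the alkene.

Step 12
Reactants: 14 cis-diol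
Product: 16 2β-acetoxy-11-[(6,8-dimethoxy-2-oxo-2H-chromen-7-yl)oxy]-5β-drim-8(12)-en-3β-ol, via cyclic methyl orthoacetate 15 (not isolated)
Conditions: MeC(OMe)3 (3 equiv), pyridinium p-toluenesulfonate (5 mol %), CH2Cl2, rt; then AcOH–H2O (4:1), 0 °C
Reagents that add atoms: trimethyl orthoacetate CC(OC)(OC)OC; water O
Why: Orthoester monoacylation of a cis-diol, where stereoelectronically controlled hydrolysis of 15 cleaves the bond to the equatorial oxygen so the acetate ends on the axial O2 and the equatorial C3 hydroxyl is freed.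

Step 13
Reactants: 16 hydroxy acetate
Product: 17 2β-acetoxy-11-[(6,8-dimethoxy-2-oxo-2H-chromen-7-yl)oxy]-5β-drim-8(12)-en-3-one
Conditions: Dess–Martin periodinane (1.5 equiv), CH2Cl2, 0 °C to rt
Reagents that add atoms: none
Why: Dess–Martin oxidation of the hindered equatorial C3 alcohol to the ketone under non-basic conditions that spare the acetate, the alkene and the coumarin.

Step 14
Reactants: 17 axial acetoxy ketone
Product: 18 target, 7-{[(1S,4aS,7R,8aS)-7-acetoxy-5,5,8a-trimethyl-2-methylidene-6-oxodecahydronaphthalen-1-yl]methoxy}-6,8-dimethoxy-2H-chromen-2-one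
Conditions: DBU (0.3 equiv), toluene, rt
Reagents that add atoms: none
Why: Base-catalysed epimerisation of an α-acetoxy ketone through its enolate, where C2 is the only enolisable position (C4 is quaternary) and the axial 2β-acetate, 1,3-diaxial to two methyls, equilibrates to the equatorial 2α-acetate (C2 = R) of the target.

**Compound list**
1 | (R)-α-ionone, (3E)-4-[(1R)-2,6,6-trimethylcyclohex-2-en-1-yl]but-3-en-2-one | CC(=O)/C=C/[C@H]1C(C)=CCCC1(C)C | starting material
2 | (R)-dihydro-α-ionone, 4-[(1R)-2,6,6-trimethylcyclohex-2-en-1-yl]butan-2-one | CC(=O)CC[C@H]1C(C)=CCCC1(C)C | intermediate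
3 | diethyl 4-[(1R)-2,6,6-trimethylcyclohex-2-en-1-yl]but-1-en-2-yl phosphate | C=C(OP(=O)(OCC)OCC)CC[C@H]1C(C)=CCCC1(C)C | intermediate
4 | (6R)-6-(but-3-yn-1-yl)-1,5,5-trimethylcyclohex-1-ene | C#CCC[C@H]1C(C)=CCCC1(C)C | intermediate
5 | methyl 5-[(1R)-2,6,6-trimethylcyclohex-2-en-1-yl]pent-2-ynoate | COC(=O)C#CCC[C@H]1C(C)=CCCC1(C)C | intermediate
6 | methyl (2Z)-3-methyl-5-[(1R)-2,6,6-trimethylcyclohex-2-en-1-yl]pent-2-enoate | COC(=O)/C=C(/C)CC[C@H]1C(C)=CCCC1(C)C | intermediate
7 | methyl (2Z)-3-methyl-5-[(1R)-2,6,6-trimethyl-4-oxocyclohex-2-en-1-yl]pent-2-enoate | COC(=O)/C=C(/C)CC[C@H]1C(C)=CC(=O)CC1(C)C | intermediate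
8 | methyl (2Z)-5-[(1S,5R)-5-acetoxy-2,6,6-trimethyl-4-oxocyclohex-2-en-1-yl]-3-methylpent-2-enoate | COC(=O)/C=C(/C)CC[C@H]1C(C)=CC(=O)[C@H](OC(C)=O)C1(C)C | intermediate
9 | (4S,6R)-4-[(3Z)-5-hydroxy-3-methylpent-3-en-1-yl]-3,5,5-trimethylcyclohex-2-ene-1,6-diol (both C1 epimers) | OC/C=C(/C)CC[C@H]1C(C)=CC(O)[C@H](O)C1(C)C | intermediate
10 | isofraxidin, 7-hydroxy-6,8-dimethoxy-2H-chromen-2-one | COc1cc2ccc(=O)oc2c(OC)c1O | starting material
11 | 7-{[(2Z)-5-[(1S,5R)-4,5-dihydroxy-2,6,6-trimethylcyclohex-2-en-1-yl]-3-methylpent-2-en-1-yl]oxy}-6,8-dimethoxy-2H-chromen-2-one (both C4 carbinol epimers) | C(/C=C(/C)CC[C@H]1C(C)=CC(O)[C@H](O)C1(C)C)Oc1c(OC)cc2ccc(=O)oc2c1OC | intermediate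
12 | 7-{[(2Z)-5-[(1S,5R)-5-hydroxy-2,6,6-trimethyl-4-oxocyclohex-2-en-1-yl]-3-methylpent-2-en-1-yl]oxy}-6,8-dimethoxy-2H-chromen-2-one | C(/C=C(/C)CC[C@H]1C(C)=CC(=O)[C@H](O)C1(C)C)Oc1c(OC)cc2ccc(=O)oc2c1OC | intermediate
13 | 3β-hydroxy-11-(ArO)-5β-drim-8(12)-en-2-one | C=C1CC[C@@H]2C(C)(C)[C@@H](O)C(=O)C[C@]2(C)[C@H]1COc1c(OC)cc2ccc(=O)oc2c1OC | intermediate
14 | 11-(ArO)-5β-drim-8(12)-ene-2β,3β-diol | C=C1CC[C@@H]2C(C)(C)[C@@H](O)[C@@H](O)C[C@]2(C)[C@H]1COc1c(OC)cc2ccc(=O)oc2c1OC | intermediate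
15 | 2β,3β-O-(1-methoxyethylidene) derivative of 14 (cyclic methyl orthoacetate, orthoester carbon unassigned) | C=C1CC[C@@H]2C(C)(C)[C@@H](O3)[C@@H](OC3(C)OC)C[C@]2(C)[C@H]1COc1c(OC)cc2ccc(=O)oc2c1OC | intermediate
16 | 2β-acetoxy-11-(ArO)-5β-drim-8(12)-en-3β-ol | C=C1CC[C@@H]2C(C)(C)[C@@H](O)[C@@H](OC(C)=O)C[C@]2(C)[C@H]1COc1c(OC)cc2ccc(=O)oc2c1OC | intermediate
17 | 2β-acetoxy-11-(ArO)-5β-drim-8(12)-en-3-one | C=C1CC[C@@H]2C(C)(C)C(=O)[C@@H](OC(C)=O)C[C@]2(C)[C@H]1COc1c(OC)cc2ccc(=O)oc2c1OC | intermediate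
18 | 2α-acetoxy-11-(ArO)-5β-drim-8(12)-en-3-one, 7-{[(1S,4aS,7R,8aS)-7-acetoxy-5,5,8a-trimethyl-2-methylidene-6-oxodecahydronaphthalen-1-yl]methoxy}-6,8-dimethoxy-2H-chromen-2-one | C=C1CC[C@@H]2C(C)(C)C(=O)[C@H](OC(C)=O)C[C@]2(C)[C@H]1COc1c(OC)cc2ccc(=O)oc2c1OC | target

**Totals and weak points**
Total step count: 14. Longest linear sequence: 14 steps (1 to 18); isofraxidin 10 enters at step 8 as bought.

The three steps most likely to fail are step 10, step 12 and step 8.

Step 10 risk: the Lewis acid may ionise the allylic aryl ether, the alkene is deactivated by its allylic oxygen, and the C9 outcome rests on a chair-like ring B. Fallback (sets out from 9, comes back at 13): the coumarin is kept out of the ring closure. Triol 9 is silylated at the primary hydroxyl (t-BuPh2SiCl, imidazole, CH2Cl2) to the tert-butyldiphenylsilyl ether diol F1. MnO2 then gives the silyloxy enone F2, and Me2AlCl closes ring B as in step 10 to the bicyclic silyl ether F3, whose silyloxy group cannot leave as an aluminium phenoxide can. Bu4NF frees the bicyclic primary alcohol F4, and a Mitsunobu reaction of this alcohol with 10 (PPh3, DIAD) returns 13.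

Step 12 risk: acetyl migration from the crowded axial O2 to O3, or poor regiocontrol in the orthoester opening. Fallback (sets out from 13, comes back at 16): the two oxygens are told apart by a protecting group instead. Ketol 13 is silylated (t-BuMe2SiOTf, 2,6-lutidine) to the 3β-silyl ether ketone F8. NaBH4/CeCl3·7H2O reduction gives the 2β-alcohol F9, forced acetylation (Ac2O, DMAP, pyridine) gives the 2β-acetate silyl ether F10, and HF·pyridine removes the silyl group to give 16.

Step 8 risk: the Mitsunobu reaction may not discriminate cleanly among the three hydroxyls of 9. Fallback (sets out from 6, comes back at 12): the ether is made before ring A is oxidised. Ester 6 is reduced with iBu2AlH to the (Z)-allylic alcohol F5, which has a single hydroxyl and couples with 10 (PPh3, DIAD) to the aryl ether F6. CrO3–3,5-dimethylpyrazole oxidises the ring allylic CH2 (the side-chain alkene is deactivated by its allylic aryloxy group) to the enone aryl ether F7. Kinetic enolate hydroxylation (LiN(SiMe3)2, then 2-(phenylsulfonyl)-3-phenyloxaziridine, THF, −78 °C) anti to the side chain then gives 12.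

**Further compounds**
F1 | step 10 | (4S,6R)-4-[(3Z)-5-{[tert-butyl(diphenyl)silyl]oxy}-3-methylpent-3-en-1-yl]-3,5,5-trimethylcyclohex-2-ene-1,6-diol (both C1 epimers) | C(/C=C(/C)CC[C@H]1C(C)=CC(O)[C@H](O)C1(C)C)O[Si](c1ccccc1)(c1ccccc1)C(C)(C)C
F2 | step 10 | (4S,6R)-4-[(3Z)-5-{[tert-butyl(diphenyl)silyl]oxy}-3-methylpent-3-en-1-yl]-6-hydroxy-3,5,5-trimethylcyclohex-2-en-1-one | C(/C=C(/C)CC[C@H]1C(C)=CC(=O)[C@H](O)C1(C)C)O[Si](c1ccccc1)(c1ccccc1)C(C)(C)C
F3 | step 10 | 11-{[tert-butyl(diphenyl)silyl]oxy}-3β-hydroxy-5β-drim-8(12)-en-2-one | C=C1CC[C@@H]2C(C)(C)[C@@H](O)C(=O)C[C@]2(C)[C@H]1CO[Si](c1ccccc1)(c1ccccc1)C(C)(C)C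
F4 | step 10 | 3β,11-dihydroxy-5β-drim-8(12)-en-2-one | C=C1CC[C@@H]2C(C)(C)[C@@H](O)C(=O)C[C@]2(C)[C@H]1CO
F5 | step 8 | (2Z)-3-methyl-5-[(1R)-2,6,6-trimethylcyclohex-2-en-1-yl]pent-2-en-1-ol | OC/C=C(/C)CC[C@H]1C(C)=CCCC1(C)C
F6 | step 8 | 6,8-dimethoxy-7-{[(2Z)-3-methyl-5-[(1R)-2,6,6-trimethylcyclohex-2-en-1-yl]pent-2-en-1-yl]oxy}-2H-chromen-2-one | C(/C=C(/C)CC[C@H]1C(C)=CCCC1(C)C)Oc1c(OC)cc2ccc(=O)oc2c1OC
F7 | step 8 | 6,8-dimethoxy-7-{[(2Z)-3-methyl-5-[(1R)-2,6,6-trimethyl-4-oxocyclohex-2-en-1-yl]pent-2-en-1-yl]oxy}-2H-chromen-2-one | C(/C=C(/C)CC[C@H]1C(C)=CC(=O)CC1(C)C)Oc1c(OC)cc2ccc(=O)oc2c1OC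
F8 | step 12 | 3β-{[tert-butyl(dimethyl)silyl]oxy}-11-(ArO)-5β-drim-8(12)-en-2-one | C=C1CC[C@@H]2C(C)(C)[C@@H](O[Si](C)(C)C(C)(C)C)C(=O)C[C@]2(C)[C@H]1COc1c(OC)cc2ccc(=O)oc2c1OC
F9 | step 12 | 3β-{[tert-butyl(dimethyl)silyl]oxy}-11-(ArO)-5β-drim-8(12)-en-2β-ol | C=C1CC[C@@H]2C(C)(C)[C@@H](O[Si](C)(C)C(C)(C)C)[C@@H](O)C[C@]2(C)[C@H]1COc1c(OC)cc2ccc(=O)oc2c1OC
F10 | step 12 | 2β-acetoxy-3β-{[tert-butyl(dimethyl)silyl]oxy}-11-(ArO)-5β-drim-8(12)-ene | C=C1CC[C@@H]2C(C)(C)[C@@H](O[Si](C)(C)C(C)(C)C)[C@@H](OC(C)=O)C[C@]2(C)[C@H]1COc1c(OC)cc2ccc(=O)oc2c1OC
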